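## Retrosynthetic overview

1. Pieces: 3,4-dimethoxybenzaldehyde 1 and a vinyl Grignard reagent give, through magnesium alkoxide 2, vinyl carbinol 3; the second arene is 1,3,5-trimethoxybenzene 4.
2. C–C disconnection (aryl–CH2): allyl cation 5, formed from 3, plus arene 4 stand behind (E)-1,3-diarylpropene 6.
3. Key disconnection (C2–O, the only stereocentre): 6 plus water, by way of radical cation 7 and benzylic radical 8, stand behind hypophaol 9.
4. Rings: none is formed; both benzene rings are bought intact.

Assumption: the target is the (S)-alcohol encoded by the SMILES; the sense of induction of the new catalyst cannot be predicted, so the anion is used as whichever antipode a first analytical run shows to give the (S)-alcohol.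

Catalyst of step 3: the ion pair of 3,6-di-tert-butyl-9-mesityl-10-phenylacridinium with a confined imidodiphosphorimidate (IDPi) anion. The anion is built from two 3,3'-bis[3,5-bis(trifluoromethyl)phenyl]-BINOL units of the same configuration and carries two N-triflyl groups. It is made by anion exchange from the acridinium tetrafluoroborate.

## Route

Step 1
Reactants: 1 3,4-dimethoxybenzaldehyde (veratraldehyde)
Product: 3 rac-1-(3,4-dimethoxyphenyl)prop-2-en-1-ol, via bromomagnesium alkoxide 2 (not isolated)
Conditions: CH2=CHMgBr (1.2 equiv, 1 M in THF), THF, 0 °C, 1 h; then sat. aq NH4Cl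
Reagents that add atoms: vinylmagnesium bromide, C=C[Mg]Br
Why: Grignard 1,2-addition to an unhindered, non-enolisable aromatic aldehyde is fast and clean; the carbinol centre is formed racemic and is erased in step 2.

Step 2
Reactants: 3 rac-1-(3,4-dimethoxyphenyl)prop-2-en-1-ol; 4 1,3,5-trimethoxybenzene (3 equiv)
Product: 6 (E)-2-[3-(3,4-dimethoxyphenyl)prop-2-en-1-yl]-1,3,5-trimethoxybenzene, via allyl cation 5 (not isolated)
Conditions: Ca(NTf2)2 (5 mol%), Bu4NPF6 (5 mol%), CH2Cl2, rt
Reagents that add atoms: none
Why: Dehydrative Friedel–Crafts allylation (SN1 type): the calcium Lewis acid ionises 3 to the dimethoxyphenyl-stabilised allyl cation 5, which the strongly nucleophilic arene 4 attacks at the unhindered terminal carbon to give the conjugated (E)-alkene, the excess of 4 suppressing double allylation.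

Step 3
Reactants: 6 (E)-2-[3-(3,4-dimethoxyphenyl)prop-2-en-1-yl]-1,3,5-trimethoxybenzene
Product: 9 hypophaol (2S)-1-(3,4-dimethoxyphenyl)-3-(2,4,6-trimethoxyphenyl)propan-2-ol, via alkene radical cation 7 (not isolated), via hydroxy benzylic radical 8 (not isolated)
Conditions: acridinium IDPi ion pair (3 mol%, whichever enantiomer leads to the (S)-alcohol), (4-MeOC6H4S)2 (10 mol%), H2O (5 equiv), CH2Cl2 (0.05 M), 450 nm LEDs, 0 °C, Ar
Reagents that add atoms: water, O
Why: Proposed new method: enantioselective anti-Markovnikov hydration through a chiral contact ion pair, in which the excited acridinium oxidises the styrene unit of 6 (its most easily oxidised site) to radical cation 7, which stays paired with the confined IDPi anion in CH2Cl2; water hydrogen-bonded to the anion then adds to C2, the alkene carbon remote from the aryl ring, on the face left open by the anion pocket, which forms the C2–O bond, sets the (S) centre and, after proton loss, gives benzylic radical 8; 8 takes a hydrogen atom from the arylthiol formed from the disulfide, and the thiyl radical is turned over by the reduced acridine radical; the closest known reactions are the racemic acridinium/thiol anti-Markovnikov hydration and hydroetherification of β-alkylstyrenes and the counteranion-directed photoredox cycloadditions of styrene radical cations.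

## Compound list

1 | 3,4-dimethoxybenzaldehyde (veratraldehyde) | COc1ccc(C=O)cc1OC | starting material
2 | bromomagnesium 1-(3,4-dimethoxyphenyl)prop-2-en-1-olate (racemic) | C=CC(O[Mg]Br)c1ccc(OC)c(OC)c1 | intermediate (not isolated)
3 | rac-1-(3,4-dimethoxyphenyl)prop-2-en-1-ol | C=CC(O)c1ccc(OC)c(OC)c1 | intermediate
4 | 1,3,5-trimethoxybenzene | COc1cc(OC)cc(OC)c1 | starting material
5 | 1-(3,4-dimethoxyphenyl)allyl cation | C=C[CH+]c1ccc(OC)c(OC)c1 | intermediate (not isolated)
6 | (E)-2-[3-(3,4-dimethoxyphenyl)prop-2-en-1-yl]-1,3,5-trimethoxybenzene | COc1cc(OC)c(C/C=C/c2ccc(OC)c(OC)c2)c(OC)c1 | intermediate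
7 | radical cation of 6 (one resonance form: charge on C2, spin on the benzylic carbon) | COc1cc(OC)c(C[CH+][CH]c2ccc(OC)c(OC)c2)c(OC)c1 | intermediate (not isolated)
8 | 1-(3,4-dimethoxyphenyl)-2-hydroxy-3-(2,4,6-trimethoxyphenyl)propan-1-yl radical, carbinol carbon already in the target configuration | COc1cc(OC)c(C[C@@H](O)[CH]c2ccc(OC)c(OC)c2)c(OC)c1 | intermediate (not isolated)
9 | hypophaol, (2S)-1-(3,4-dimethoxyphenyl)-3-(2,4,6-trimethoxyphenyl)propan-2-ol | COc1cc(OC)c(C[C@@H](O)Cc2ccc(OC)c(OC)c2)c(OC)c1 | target

## Step count and risks

Total step count: 3. Longest linear sequence: 3 steps (1 → 3 → 6 → 9).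

Steps most likely to fail, in order of risk:

Step 3 (the proposed new reaction). The risks are low enantioselectivity, cyclobutane dimers of 6 from radical cation 7, acid-promoted Markovnikov addition, and over-oxidation with C–C fragmentation of the electron-rich product 9 at high conversion. The fallback uses known chemistry and sets out from alkene 6. Shi asymmetric epoxidation with the D-fructose-derived ketone (KHSO5 as Oxone, 2KHSO5·KHSO4·K2SO4; K2CO3, Bu4NHSO4, MeCN/dimethoxymethane/aqueous buffer pH 10.5, 0 °C) gives (2R,3R)-2-(3,4-dimethoxyphenyl)-3-[(2,4,6-trimethoxyphenyl)methyl]oxirane F6, with the face selectivity known for trans-β-methylstyrene. The crude, acid-sensitive epoxide is then hydrogenolysed at the benzylic C–O bond only (H2 1 atm, palladium metal on carbon, Pd/C 10 wt%, EtOAc with 1% Et3N, rt). The C2–O bond and its configuration are untouched, and the fallback comes back to the route at target 9. This costs one extra step, and the stereocentre is still set in a C–O bond-forming step.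

Step 2. The risks are attack at the benzylic carbon of cation 5 (branched isomer), double allylation of 4, and acid-driven oligomerisation of the electron-rich styrene 6. The fallback sets out from 3 and 4 and replaces the cationic C–C bond formation by a neutral organometallic one. Acetylation of 3 (Ac2O, Et3N, DMAP cat., CH2Cl2, 0 °C) gives 1-(3,4-dimethoxyphenyl)prop-2-en-1-yl acetate F3. Arene 4 is lithiated between two methoxy groups (n-BuLi, THF, 0 °C to rt) to (2,4,6-trimethoxyphenyl)lithium F4 and transmetallated with ZnCl2 to chloro(2,4,6-trimethoxyphenyl)zinc F5. Pd(PPh3)4-catalysed allyl–aryl coupling of F5 with F3 (Negishi type, THF, rt) gives the linear (E)-alkene and comes back to the route at 6.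

Step 1. The addition itself is reliable; the risk is that the electron-rich secondary allylic alcohol 3 ionises, rearranges or oligomerises on isolation or storage. The fallback sets out from 1. Horner–Wadsworth–Emmons olefination with triethyl phosphonoacetate (NaH, THF, 0 °C to rt) gives ethyl (E)-3-(3,4-dimethoxyphenyl)prop-2-enoate F1. Reduction with i-Bu2AlH (CH2Cl2, −78 °C) gives (E)-3-(3,4-dimethoxyphenyl)prop-2-en-1-ol F2, a robust primary cinnamyl alcohol. Under the step 2 conditions (40 °C if needed) F2 ionises to the same allyl cation 5 and comes back to the route at alkene 6.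

## Further compounds

F1 | step 1 | ethyl (E)-3-(3,4-dimethoxyphenyl)prop-2-enoate | CCOC(=O)/C=C/c1ccc(OC)c(OC)c1
F2 | step 1 | (E)-3-(3,4-dimethoxyphenyl)prop-2-en-1-ol | OC/C=C/c1ccc(OC)c(OC)c1
F3 | step 2 | 1-(3,4-dimethoxyphenyl)prop-2-en-1-yl acetate (racemic) | C=CC(OC(C)=O)c1ccc(OC)c(OC)c1
F4 | step 2 | (2,4,6-trimethoxyphenyl)lithium | [Li]c1c(OC)cc(OC)cc1OC
F5 | step 2 | chloro(2,4,6-trimethoxyphenyl)zinc | Cl[Zn]c1c(OC)cc(OC)cc1OC
F6 | step 3 | (2R,3R)-2-(3,4-dimethoxyphenyl)-3-[(2,4,6-trimethoxyphenyl)methyl]oxirane | COc1ccc(cc1OC)[C@H]1O[C@@H]1Cc1c(OC)cc(OC)cc1OC
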